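**Strategy.** Germacrane numbering is used. Everything rests on disconnecting C6–C7, the bond shared by the ten-membered carbocycle (C1–C10) and the α-methylene-γ-butyrolactone (C6, C7, C11, C12, O), whose O–C6–C7–C11=C13 array is a masked homoallylic alcohol. An intramolecular Nozaki–Hiyama allylation joins the C6 aldehyde of a (Z)-enal to C7 of an allylchromium made from a C13 allylic bromide. In one operation it closes the carbocycle, sets C6 and C7, creates the exocyclic methylene and lets the C6 alkoxide lactonise onto the C12 ester. The precursor is an acyclic bromo enal diester already carrying the C9 ester and a silylated C8 oxygen, built from neryl acetate.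

Key step: step 20

Remark: the C9 ester is read as (2R,3S)-3-hydroxy-2-methylbutanoate and the C8 ester as (2S,3S)-2,3-epoxy-2-methylbutanoate. TBS = tert-butyldimethylsilyl, TES = triethylsilyl.

**Acid for the C9 ester (steps 1–3)**

Step 1
Reactants: 1 (R)-4-benzyl-3-propanoyl-1,3-oxazolidin-2-one
Product: 3 (R)-4-benzyl-3-[(2R,3S)-3-hydroxy-2-methylbutanoyl]-1,3-oxazolidin-2-one, via dibutylboron (Z)-enolate 2 (not isolated)
Conditions: Bu2BOTf, iPr2NEt, CH2Cl2, 0 °C; MeCHO, −78 to 0 °C; pH 7 buffer, MeOH, H2O2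
Reagents that add atoms: acetaldehyde, CC=O
Why: Evans syn aldol reaction; the (Z)-boron enolate reacts through a Zimmerman–Traxler chair on the face left open by the (R)-benzyl auxiliary, setting C2′ (R) and C3′ (S).

Step 2
Reactants: 3 (R)-4-benzyl-3-[(2R,3S)-3-hydroxy-2-methylbutanoyl]-1,3-oxazolidin-2-one
Product: 4 (R)-4-benzyl-3-[(2R,3S)-3-(tert-butyldimethylsilyloxy)-2-methylbutanoyl]-1,3-oxazolidin-2-one
Conditions: TBSOTf, 2,6-lutidine, CH2Cl2, 0 °C
Reagents that add atoms: tert-butyldimethylsilyl triflate, CC(C)(C)[Si](C)(C)OS(=O)(=O)C(F)(F)F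
Why: Silylation of the secondary alcohol under non-epimerising conditions masks the hydroxyl that must stay free of acylation later.

Step 3
Reactants: 4 (R)-4-benzyl-3-[(2R,3S)-3-(tert-butyldimethylsilyloxy)-2-methylbutanoyl]-1,3-oxazolidin-2-one
Product: 6 (2R,3S)-3-(tert-butyldimethylsilyloxy)-2-methylbutanoic acid, via peroxy acid 5 (not isolated)
Conditions: LiOH, H2O2, THF/H2O, 0 °C; Na2SO3; HCl to pH 3
Reagents that add atoms: hydrogen peroxide, OO
Why: Hydroperoxide attacks the exocyclic imide carbonyl selectively (Evans auxiliary cleavage) and sulfite reduces the peracid, without touching the α-stereocentre.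

**Acid for the C8 ester (steps 4–6)**

Step 4
Reactants: 7 methyl (2Z)-2-methylbut-2-enoate (methyl angelate)
Product: 8 (2Z)-2-methylbut-2-en-1-ol
Conditions: iBu2AlH (DIBAL-H), CH2Cl2, −78 to 0 °C; Rochelle salt
Reagents that add atoms: none
Why: 1,2-Reduction of the enoate by the aluminium hydride gives the allylic alcohol with the Z geometry retained.

Step 5
Reactants: 8 (2Z)-2-methylbut-2-en-1-ol
Product: 9 [(2R,3S)-2,3-dimethyloxiran-2-yl]methanol
Conditions: Ti(OiPr)4 (cat.), D-(−)-diethyl tartrate, tBuOOH, 4 Å sieves, CH2Cl2, −20 °C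
Reagents that add atoms: tert-butyl hydroperoxide, CC(C)(C)OO
Why: Sharpless asymmetric epoxidation; D-(−)-tartrate directs oxygen to the face that gives the (2R,3S)-epoxide, and syn delivery keeps the two methyl groups trans as in the Z alkene.

Step 6
Reactants: 9 [(2R,3S)-2,3-dimethyloxiran-2-yl]methanol
Product: 11 (2S,3S)-2,3-dimethyloxirane-2-carboxylic acid, via epoxy aldehyde 10 (not isolated)
Conditions: RuCl3 (cat.), NaIO4, MeCN/EtOAc/H2O, rt
Reagents that add atoms: water, O
Why: Ruthenium tetroxide oxidation of the primary alcohol through the aldehyde hydrate leaves both epoxide centres untouched (the C2 descriptor changes only by priority).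

**Alkenyl bromide carrying C7, C11, C12 and C13 (steps 7–8)**

Step 7
Reactants: 12 methyl 2-(bromomethyl)prop-2-enoate
Product: 14 methyl (2Z)-3-bromo-2-(bromomethyl)prop-2-enoate, via tribromide 13 (not isolated)
Conditions: Br2, CH2Cl2, 0 °C; then iPr2NEt, 0 °C to rt
Reagents that add atoms: bromine, BrBr
Why: Bromine addition followed by E2 dehydrobromination of the symmetric tribromide with a hindered base should place the vinylic bromine trans to the ester, as in the methacrylate series.

Step 8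
Reactants: 14 methyl (2Z)-3-bromo-2-(bromomethyl)prop-2-enoate
Product: 15 methyl (2E)-2-(acetoxymethyl)-3-bromoprop-2-enoate
Conditions: KOAc, DMF, 0 °C to rt
Reagents that add atoms: potassium acetate, CC(=O)[O-].[K+]
Why: SN2 displacement of the activated allylic bromide by acetate leaves the vinylic bromide and the alkene geometry unchanged.

**Main line (steps 9–23)**

Step 9
Reactants: 16 neryl acetate, (2Z)-3,7-dimethylocta-2,6-dien-1-yl acetate
Product: 18 (2Z)-3-methyl-6-oxohex-2-en-1-yl acetate, via ozonide 17 (not isolated)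
Conditions: O3 (1.0 equiv), CH2Cl2, −78 °C; then Me2S, −78 °C to rt
Reagents that add atoms: ozone, O=[O+][O-]
Why: Ozonolysis with one equivalent of ozone should cleave the remote, more electron-rich alkene in preference to the one deactivated by the allylic acetate.

Step 10
Reactants: 18 (2Z)-3-methyl-6-oxohex-2-en-1-yl acetate
Product: 19 methyl (2Z,6Z)-8-acetoxy-2-iodo-6-methylocta-2,6-dienoate
Conditions: Ph3P=CHCO2Me, NIS, CH2Cl2, −20 °C; then 18, rt
Reagents that add atoms: methyl (triphenylphosphoranylidene)acetate, COC(=O)C=P(c1ccccc1)(c1ccccc1)c1ccccc1; N-iodosuccinimide, O=C1CCC(=O)N1I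
Why: Wittig olefination with the iodinated stabilised ylide should place the chain trans to the ester, giving the (Z)-α-iodo enoate that fixes the C1=C10 geometry.

Step 11
Reactants: 19 methyl (2Z,6Z)-8-acetoxy-2-iodo-6-methylocta-2,6-dienoate
Product: 20 methyl (2E,6Z)-8-acetoxy-2-[(1E)-3-hydroxyprop-1-en-1-yl]-6-methylocta-2,6-dienoate
Conditions: Pd2(dba)3 (cat.), AsPh3, CuI, NMP, rt
Reagents that add atoms: (2E)-3-(tributylstannyl)prop-2-en-1-ol, CCCC[Sn](CCCC)(CCCC)/C=C/CO
Why: Stille coupling of the α-iodo enoate with the (E)-alkenylstannane proceeds with retention at both alkenes.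

Step 12
Reactants: 20 methyl (2E,6Z)-8-acetoxy-2-[(1E)-3-hydroxyprop-1-en-1-yl]-6-methylocta-2,6-dienoate
Product: 21 methyl (2E,6Z)-8-acetoxy-2-[(2S,3S)-3-(hydroxymethyl)oxiran-2-yl]-6-methylocta-2,6-dienoate
Conditions: Ti(OiPr)4 (cat.), L-(+)-diethyl tartrate, tBuOOH, 4 Å sieves, CH2Cl2, −20 °C
Reagents that add atoms: tert-butyl hydroperoxide, CC(C)(C)OO
Why: Sharpless asymmetric epoxidation acts only on the alkene of the allylic alcohol, and L-(+)-tartrate gives the (2S,3S)-epoxide that fixes the later C9 configuration.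

Step 13
Reactants: 21 methyl (2E,6Z)-8-acetoxy-2-[(2S,3S)-3-(hydroxymethyl)oxiran-2-yl]-6-methylocta-2,6-dienoate; 6 (2R,3S)-3-(tert-butyldimethylsilyloxy)-2-methylbutanoic acid
Product: 22 methyl (2E,6Z)-8-acetoxy-2-[(1R,2S)-2,3-dihydroxy-1-{[(2R,3S)-3-(tert-butyldimethylsilyloxy)-2-methylbutanoyl]oxy}propyl]-6-methylocta-2,6-dienoate
Conditions: Ti(OiPr)4 (1.5 equiv), CH2Cl2, rt; aq. tartaric acid
Reagents that add atoms: none
Why: Titanium-assisted opening of the 2,3-epoxy alcohol by the carboxylic acid at C3 (Sharpless regioselective opening, reinforced by the allylic position) occurs with inversion, installing the C9 ester and the (9R) centre together.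

Step 14
Reactants: 22 methyl (2E,6Z)-8-acetoxy-2-[(1R,2S)-2,3-dihydroxy-1-{[(2R,3S)-3-(tert-butyldimethylsilyloxy)-2-methylbutanoyl]oxy}propyl]-6-methylocta-2,6-dienoate
Product: 23 methyl (2E,6Z)-8-acetoxy-6-methyl-2-[(1R)-2-oxo-1-{[(2R,3S)-3-(tert-butyldimethylsilyloxy)-2-methylbutanoyl]oxy}ethyl]octa-2,6-dienoate
Conditions: NaIO4, THF/pH 7 buffer, 0 °C
Reagents that add atoms: none
Why: Periodate glycol cleavage removes the terminal carbinol carbon under near-neutral conditions and leaves C8 as an aldehyde next to the intact C9 centre.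

Step 15
Reactants: 23 methyl (2E,6Z)-8-acetoxy-6-methyl-2-[(1R)-2-oxo-1-{[(2R,3S)-3-(tert-butyldimethylsilyloxy)-2-methylbutanoyl]oxy}ethyl]octa-2,6-dienoate; 15 methyl (2E)-2-(acetoxymethyl)-3-bromoprop-2-enoate
Product: 24 dimethyl (2E,4S,5R,6E)-2-(acetoxymethyl)-6-[(4Z)-6-acetoxy-4-methylhex-4-en-1-ylidene]-4-hydroxy-5-{[(2R,3S)-3-(tert-butyldimethylsilyloxy)-2-methylbutanoyl]oxy}hept-2-enedioate
Conditions: CrCl2 (4 equiv), NiCl2 (2 mol %), DMSO, rt
Reagents that add atoms: none
Why: Nozaki–Hiyama–Kishi alkenylation; the alkenylchromium formed with retention should add to the α-acyloxy aldehyde under Felkin–Anh (polar) control to give the 8,9-anti alcohol (8S), and the ester trans to C8 cannot lactonise.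

Step 16
Reactants: 24 dimethyl (2E,4S,5R,6E)-2-(acetoxymethyl)-6-[(4Z)-6-acetoxy-4-methylhex-4-en-1-ylidene]-4-hydroxy-5-{[(2R,3S)-3-(tert-butyldimethylsilyloxy)-2-methylbutanoyl]oxy}hept-2-enedioate
Product: 25 the 4-O-triethylsilyl ether of 24 (C8–OTES)
Conditions: Et3SiOTf, 2,6-lutidine, CH2Cl2, −78 °C
Reagents that add atoms: triethylsilyl triflate, CC[Si](CC)(CC)OS(=O)(=O)C(F)(F)F
Why: Silylation gives a C8 ether that is a poor leaving group in the chromium step and is removable later in the presence of the TBS ether.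

Step 17
Reactants: 25 the 4-O-triethylsilyl ether of 24
Product: 26 dimethyl (2E,4S,5R,6E)-2-(hydroxymethyl)-6-[(4Z)-6-hydroxy-4-methylhex-4-en-1-ylidene]-5-{[(2R,3S)-3-(tert-butyldimethylsilyloxy)-2-methylbutanoyl]oxy}-4-(triethylsilyloxy)hept-2-enedioate
Conditions: K2CO3 (cat.), MeOH, 0 °C
Reagents that add atoms: none
Why: Mild methanolysis should cleave the two primary allylic acetates much faster than the hindered, α-branched secondary ester at C9.

Step 18
Reactants: 26 the C6,C13 diol
Product: 27 dimethyl (2E,4S,5R,6E)-2-(hydroxymethyl)-6-[(4Z)-4-methyl-6-oxohex-4-en-1-ylidene]-5-{[(2R,3S)-3-(tert-butyldimethylsilyloxy)-2-methylbutanoyl]oxy}-4-(triethylsilyloxy)hept-2-enedioate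
Conditions: MnO2, CH2Cl2, rt
Reagents that add atoms: none
Why: MnO2 oxidises the electron-rich allylic alcohol at C6 much faster than the electron-poor 2-(hydroxymethyl)enoate, and the Z geometry of the enal is retained.

Step 19
Reactants: 27 the C6 enal with free C13 hydroxyl
Product: 28 dimethyl (2Z,4S,5R,6E)-2-(bromomethyl)-6-[(4Z)-4-methyl-6-oxohex-4-en-1-ylidene]-5-{[(2R,3S)-3-(tert-butyldimethylsilyloxy)-2-methylbutanoyl]oxy}-4-(triethylsilyloxy)hept-2-enedioate
Conditions: NBS, Me2S, CH2Cl2, −20 to 0 °C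
Reagents that add atoms: N-bromosuccinimide, O=C1CCC(=O)N1Br
Why: Corey–Kim bromination (alkoxysulfonium, then SN2 by bromide) converts the allylic alcohol into the bromide without the aldehyde olefination that an Appel reagent could cause.

Step 20
Reactants: 28 the bromo enal
Product: 30 methyl (1(10)E,4Z,6R,7S,8S,9R)-9-{[(2R,3S)-3-(tert-butyldimethylsilyloxy)-2-methylbutanoyl]oxy}-12-oxo-8-(triethylsilyloxy)-6,12-epoxygermacra-1(10),4,11(13)-trien-14-oate, via seco hydroxy ester 29 (not isolated)
Conditions: CrCl2 (10 equiv), DMF, rt, syringe-pump addition of 28 (final 2 mM); aq. NH4Cl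
Reagents that add atoms: none
Why: CrCl2 reduces the allylic C13–Br bond to an allylchromium (trivalent chromium) that equilibrates by 1,3-metal shift and adds through C7 to the C6 aldehyde in a closed six-membered chair transition state, after which the C6 chromium alkoxide of 29 attacks the C12 methyl ester and expels methoxide. The closest known reaction type is the intramolecular Nozaki–Hiyama (Barbier-type) 2-(alkoxycarbonyl)allylation of aldehydes used to close germacranolide rings, an umpolung of the allylic bromide. The ten-membered carbocycle closes by exo addition of C7 to the aldehyde carbon C6, with the two cis ring alkenes (C4=C5, C1=C10) acting as turn elements, and the five-membered lactone closes by 5-exo-trig acyl substitution at C12. C7 is set by the C8 stereocentre: 1,3-allylic strain keeps H8 in the plane of the C7=C11 bond, so C6 should bond anti to the C8–C9 ring bond and gauche to the silyloxy group, giving the (7S,8S) relationship. C6 is set by the chair, in which the C5 and C8 ring branches are both equatorial, which should give the anti adduct and hence the trans-fused lactone (6R). The step needs ring closure over oligomerisation and reduction of the bromide only, secured by slow addition to about 2 mM and the mildness of CrCl2; the silyl ether at C8 is a poor leaving group, which suppresses 1,4-elimination from the allylmetal, and it leaves O6 as the only oxygen able to lactonise.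

Step 21
Reactants: 30 the C8 triethylsilyl ether lactone
Product: 31 methyl (1(10)E,4Z,6R,7R,8S,9R)-9-{[(2R,3S)-3-(tert-butyldimethylsilyloxy)-2-methylbutanoyl]oxy}-8-hydroxy-12-oxo-6,12-epoxygermacra-1(10),4,11(13)-trien-14-oate (same spatial arrangement as 30; the C7 descriptor changes by priority only)
Conditions: PPTS, MeOH, 0 °C to rt
Reagents that add atoms: none
Why: Mildly acidic methanolysis removes the secondary TES ether and spares the more robust secondary TBS ether, the esters and the lactone.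

Step 22
Reactants: 31 the C8 alcohol; 11 (2S,3S)-2,3-dimethyloxirane-2-carboxylic acid
Product: 33 the 3′-O-TBS ether of the target (8-epoxyangelate, 9-silyloxy ester), via mixed anhydride 32 (not isolated)
Conditions: 2,4,6-Cl3C6H2COCl, Et3N, THF, rt; then 31, DMAP, toluene, rt
Reagents that add atoms: none
Why: Yamaguchi esterification through the trichlorobenzoyl mixed anhydride acylates the hindered C8 hydroxyl with the α-quaternary epoxy acid with retention at C8; the alcohol is used directly to limit acyl migration from O9.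

Step 23
Reactants: 33 the 3′-O-TBS ether of the target
Product: 34 the target, methyl (1(10)E,4Z,6R,7S,8S,9R)-8-{[(2S,3S)-2,3-dimethyloxiran-2-yl]carbonyloxy}-9-{[(2R,3S)-3-hydroxy-2-methylbutanoyl]oxy}-12-oxo-6,12-epoxygermacra-1(10),4,11(13)-trien-14-oate
Conditions: HF·pyridine, pyridine, THF, 0 °C to rt
Reagents that add atoms: none
Why: Buffered fluoride desilylation frees the side-chain hydroxyl without opening the electron-poor epoxide or disturbing the esters and the α-methylene lactone.

**Compound list**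

1 | (R)-4-benzyl-3-propanoyl-1,3-oxazolidin-2-one | CCC(=O)N1[C@H](Cc2ccccc2)COC1=O | starting material
2 | dibutylboron (Z)-enolate of 1 | C/C=C(\OB(CCCC)CCCC)N1[C@H](Cc2ccccc2)COC1=O | intermediate
3 | (R)-4-benzyl-3-[(2R,3S)-3-hydroxy-2-methylbutanoyl]-1,3-oxazolidin-2-one | O=C(N1[C@H](Cc2ccccc2)COC1=O)[C@H](C)[C@H](C)O | intermediate
4 | (R)-4-benzyl-3-[(2R,3S)-3-(tert-butyldimethylsilyloxy)-2-methylbutanoyl]-1,3-oxazolidin-2-one | O=C(N1[C@H](Cc2ccccc2)COC1=O)[C@H](C)[C@H](C)O[Si](C)(C)C(C)(C)C | intermediate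
5 | (2R,3S)-3-(tert-butyldimethylsilyloxy)-2-methylbutaneperoxoic acid | OOC(=O)[C@H](C)[C@H](C)O[Si](C)(C)C(C)(C)C | intermediate
6 | (2R,3S)-3-(tert-butyldimethylsilyloxy)-2-methylbutanoic acid | OC(=O)[C@H](C)[C@H](C)O[Si](C)(C)C(C)(C)C | intermediate
7 | methyl (2Z)-2-methylbut-2-enoate (methyl angelate) | C/C=C(/C)C(=O)OC | starting material
8 | (2Z)-2-methylbut-2-en-1-ol | C/C=C(/C)CO | intermediate
9 | [(2R,3S)-2,3-dimethyloxiran-2-yl]methanol | OC[C@@]1(C)O[C@H]1C | intermediate
10 | (2S,3S)-2,3-dimethyloxirane-2-carbaldehyde | O=C[C@@]1(C)O[C@H]1C | intermediate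
11 | (2S,3S)-2,3-dimethyloxirane-2-carboxylic acid | OC(=O)[C@@]1(C)O[C@H]1C | intermediate
12 | methyl 2-(bromomethyl)prop-2-enoate | C=C(CBr)C(=O)OC | starting material
13 | methyl 2,3-dibromo-2-(bromomethyl)propanoate | COC(=O)C(Br)(CBr)CBr | intermediate
14 | methyl (2Z)-3-bromo-2-(bromomethyl)prop-2-enoate | COC(=O)/C(CBr)=C/Br | intermediate
15 | methyl (2E)-2-(acetoxymethyl)-3-bromoprop-2-enoate | COC(=O)/C(COC(C)=O)=C/Br | intermediate
16 | neryl acetate | CC(=O)OC/C=C(/C)CCC=C(C)C | starting material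
17 | ozonide of the 6,7-alkene of neryl acetate | CC(=O)OC/C=C(/C)CCC1OOC(C)(C)O1 | intermediate
18 | (2Z)-3-methyl-6-oxohex-2-en-1-yl acetate | CC(=O)OC/C=C(/C)CCC=O | intermediate
19 | methyl (2Z,6Z)-8-acetoxy-2-iodo-6-methylocta-2,6-dienoate | CC(=O)OC/C=C(/C)CC/C=C(/C(=O)OC)I | intermediate
20 | methyl (2E,6Z)-8-acetoxy-2-[(1E)-3-hydroxyprop-1-en-1-yl]-6-methylocta-2,6-dienoate | CC(=O)OC/C=C(/C)CC/C=C(/C(=O)OC)\C=C\CO | intermediate
21 | methyl (2E,6Z)-8-acetoxy-2-[(2S,3S)-3-(hydroxymethyl)oxiran-2-yl]-6-methylocta-2,6-dienoate | CC(=O)OC/C=C(/C)CC/C=C(/C(=O)OC)[C@@H]1O[C@H]1CO | intermediate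
22 | C9 ester diol (1R,2S in the propyl unit) | CC(=O)OC/C=C(/C)CC/C=C(/C(=O)OC)[C@@H](OC(=O)[C@H](C)[C@H](C)O[Si](C)(C)C(C)(C)C)[C@@H](O)CO | intermediate
23 | α-acyloxy aldehyde (C8 aldehyde, 9R) | CC(=O)OC/C=C(/C)CC/C=C(/C(=O)OC)[C@@H](OC(=O)[C@H](C)[C@H](C)O[Si](C)(C)C(C)(C)C)C=O | intermediate
24 | C8 alcohol diacetate (8S,9R) | CC(=O)OC/C=C(/C)CC/C=C(/C(=O)OC)[C@@H](OC(=O)[C@H](C)[C@H](C)O[Si](C)(C)C(C)(C)C)[C@@H](O)/C=C(/C(=O)OC)COC(C)=O | intermediate
25 | C8 triethylsilyl ether diacetate | CC(=O)OC/C=C(/C)CC/C=C(/C(=O)OC)[C@@H](OC(=O)[C@H](C)[C@H](C)O[Si](C)(C)C(C)(C)C)[C@@H](O[Si](CC)(CC)CC)/C=C(/C(=O)OC)COC(C)=O | intermediate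
26 | C6,C13 diol | OC/C=C(/C)CC/C=C(/C(=O)OC)[C@@H](OC(=O)[C@H](C)[C@H](C)O[Si](C)(C)C(C)(C)C)[C@@H](O[Si](CC)(CC)CC)/C=C(/C(=O)OC)CO | intermediate
27 | C6 (Z)-enal with C13 hydroxyl | O=C/C=C(/C)CC/C=C(/C(=O)OC)[C@@H](OC(=O)[C@H](C)[C@H](C)O[Si](C)(C)C(C)(C)C)[C@@H](O[Si](CC)(CC)CC)/C=C(/C(=O)OC)CO | intermediate
28 | bromo enal (C13 bromide, C6 aldehyde) | O=C/C=C(/C)CC/C=C(/C(=O)OC)[C@@H](OC(=O)[C@H](C)[C@H](C)O[Si](C)(C)C(C)(C)C)[C@@H](O[Si](CC)(CC)CC)/C=C(/C(=O)OC)CBr | intermediate
29 | seco hydroxy ester (ten-membered ring closed, lactone open; 6R,7S,8S,9R) | C=C(C(=O)OC)[C@H]1[C@H](O)/C=C(/C)CC/C=C(/C(=O)OC)[C@@H](OC(=O)[C@H](C)[C@H](C)O[Si](C)(C)C(C)(C)C)[C@H]1O[Si](CC)(CC)CC | intermediate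
30 | trans-fused 6,12-lactone with C8–OTES (6R,7S,8S,9R) | C=C1C(=O)O[C@@H]2/C=C(/C)CC/C=C(/C(=O)OC)[C@@H](OC(=O)[C@H](C)[C@H](C)O[Si](C)(C)C(C)(C)C)[C@@H](O[Si](CC)(CC)CC)[C@@H]12 | intermediate
31 | trans-fused 6,12-lactone with C8–OH (6R,7R,8S,9R) | C=C1C(=O)O[C@@H]2/C=C(/C)CC/C=C(/C(=O)OC)[C@@H](OC(=O)[C@H](C)[C@H](C)O[Si](C)(C)C(C)(C)C)[C@@H](O)[C@@H]12 | intermediate
32 | (2S,3S)-2,3-dimethyloxirane-2-carboxylic 2,4,6-trichlorobenzoic anhydride | O=C(OC(=O)[C@@]1(C)O[C@H]1C)c1c(Cl)cc(Cl)cc1Cl | intermediate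
33 | 3′-O-TBS ether of the target | C=C1C(=O)O[C@@H]2/C=C(/C)CC/C=C(/C(=O)OC)[C@@H](OC(=O)[C@H](C)[C@H](C)O[Si](C)(C)C(C)(C)C)[C@@H](OC(=O)[C@@]3(C)O[C@H]3C)[C@@H]12 | intermediate
34 | CNP0135583.1 | C=C1C(=O)O[C@@H]2/C=C(/C)CC/C=C(/C(=O)OC)[C@@H](OC(=O)[C@H](C)[C@H](C)O)[C@@H](OC(=O)[C@@]3(C)O[C@H]3C)[C@@H]12 | target

**Totals.** 23 steps in all; the longest linear sequence is 15 steps (steps 9–23, from neryl acetate).

**Steps most likely to fail**

Step 20. The ring closure may run through the syn chair (C8 branch axial) and give the cis-fused C6 epimer, or be eroded by oligomerisation of the allylchromium. The fallback sets out from bromo enal 28 and comes back at lactone 30. The closure product, the cis-fused (6S)-lactone F1, is treated with catalytic Pd(PPh3)4 (zerovalent palladium) in THF. Ionisation of the allylic C6–O bond to a π-allylpalladium carboxylate, face exchange by palladium–palladium displacement and re-closure at C6 replace kinetic control by thermodynamic control. This should funnel the material to the trans-fused lactone 30, expected to be the less strained epimer on this ring.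

Step 15. Facial control in the addition to the α-acyloxy aldehyde may be poor, and the aldehyde may enolise and lose the C9 configuration or eliminate the acyloxy group before it is captured. The fallback sets out from diol 22 and comes back at 25; it keeps the C8 centre already set by the epoxidation instead of re-creating it. Both hydroxyls are silylated (Et3SiOTf, 2,6-lutidine) to the bis(triethylsilyl) ether F2. Swern oxidation converts the primary silyl ether selectively into the aldehyde F3. Addition of [1-(methoxycarbonyl)vinyl]diisobutylalane (from methyl propiolate, iBu2AlH and N-methylmorpholine N-oxide) gives the α-methylene-β-hydroxy ester F4 as an inconsequential mixture at the new carbinol. Acetylation (Ac2O, DMAP) gives the acetate F5, and DABCO-catalysed allylic transposition (SN2′ then SN2′) moves the acetate to the primary position, giving 25.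

Step 13. The carboxylate may open the doubly allylic epoxide by the SN2′ path at C1 or with loss of stereochemical integrity, and the product ester may migrate to the neighbouring hydroxyl. The fallback sets out from iodide 19 and comes back at aldehyde 23; it makes the C9–O bond by carbonyl addition and attaches the acid by esterification. Chromium-mediated coupling (CrCl2, NiCl2 cat., DMSO) of 19 with (S)-2,2-dimethyl-1,3-dioxolane-4-carbaldehyde should give the Felkin–Anh anti alcohol F6. Yamaguchi esterification with acid 6 gives the ester F7, and H5IO6 in EtOAc hydrolyses the acetonide and cleaves the diol in one flask to give 23.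

**Further compounds**

F1 | step 20 | cis-fused (6S)-lactone, C6 epimer of 30 | C=C1C(=O)O[C@H]2/C=C(/C)CC/C=C(/C(=O)OC)[C@@H](OC(=O)[C@H](C)[C@H](C)O[Si](C)(C)C(C)(C)C)[C@@H](O[Si](CC)(CC)CC)[C@@H]12
F2 | step 15 | bis(triethylsilyl) ether of diol 22 | CC(=O)OC/C=C(/C)CC/C=C(/C(=O)OC)[C@@H](OC(=O)[C@H](C)[C@H](C)O[Si](C)(C)C(C)(C)C)[C@@H](O[Si](CC)(CC)CC)CO[Si](CC)(CC)CC
F3 | step 15 | α-triethylsilyloxy aldehyde (C7 aldehyde, 8R,9R) | CC(=O)OC/C=C(/C)CC/C=C(/C(=O)OC)[C@@H](OC(=O)[C@H](C)[C@H](C)O[Si](C)(C)C(C)(C)C)[C@@H](O[Si](CC)(CC)CC)C=O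
F4 | step 15 | α-methylene-β-hydroxy ester (C7 epimers) | CC(=O)OC/C=C(/C)CC/C=C(/C(=O)OC)[C@@H](OC(=O)[C@H](C)[C@H](C)O[Si](C)(C)C(C)(C)C)[C@@H](O[Si](CC)(CC)CC)C(O)C(=C)C(=O)OC
F5 | step 15 | secondary allylic acetate of F4 | CC(=O)OC/C=C(/C)CC/C=C(/C(=O)OC)[C@@H](OC(=O)[C@H](C)[C@H](C)O[Si](C)(C)C(C)(C)C)[C@@H](O[Si](CC)(CC)CC)C(OC(C)=O)C(=C)C(=O)OC
F6 | step 13 | anti alcohol from 19 and (S)-glyceraldehyde acetonide | CC(=O)OC/C=C(/C)CC/C=C(/C(=O)OC)[C@@H](O)[C@@H]1COC(C)(C)O1
F7 | step 13 | C9 ester acetonide | CC(=O)OC/C=C(/C)CC/C=C(/C(=O)OC)[C@@H](OC(=O)[C@H](C)[C@H](C)O[Si](C)(C)C(C)(C)C)[C@@H]1COC(C)(C)O1
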